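**Retrosynthetic overview**

1. Germacrane numbering: C1(H)=C10(Me), C2(OH), C3H2, C4(Me)=C5(H), C6(O-acyl), C7, C8(O-lactone), C9(OH). C11, C12 and C13 are the lactone α-carbon, the carbonyl carbon and the =CH2 carbon.
2. The γ-lactone is the last ring. It is closed at C7–C11 from the 8-O-(2-bromoacrylate) of an all-Z cyclodecatrienone by Heck carbopalladation. The same operation forms the C6–O bond to (R)-2-methylbutanoate.
3. Enabling feature: C7 lies between C8 and C6. The oxygen on C8 can carry C11 into a 5-exo closure, and C6 is allylic to the C4=C5 bond of the ten-membered ring. C7–C11 plus C6–O is therefore the anti 1,2-difunctionalisation of a C4=C5–C6=C7 diene through a C4–C5–C6 π-allyl unit.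
4. Ten-membered ring: both ring alkenes are Z and C2 lies 1,6 across the ring from C7, so the carbocycle is the C2–C7 seco form of a cis-decalin. Grob fragmentation of this temporary C2–C7 bond (C2 alkoxide pushes, C6 mesylate leaves) releases the ring with a third Z alkene, C6=C7.
5. Rings A (C2–C7) and B (C7–C10, C1, C2) form together first, by an asymmetric quinone Diels–Alder reaction. The convex face of the adduct then sets C8 (hydride) and C9 (singlet oxygen). Ring order: A and B in step 2, the ten-membered ring in step 10, the lactone in step 13.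

Key step: step 13

Convention: the numbering above is kept for all intermediates. The carbocycle is drawn flat with C1 to C10 running clockwise, and "up" points to the viewer. In the target, O2, O6, O8 and H7 are up, and O9 and C11 are down.

Assumption: (R)-2-methylbutanoic acid 18 is bought as the single enantiomer, and the sense of induction in step 2 follows the usual facial model of this catalyst class (the mirror-image catalyst is used if the opposite adduct forms).

**Step 1**
Reactants: 1 3-methylbut-2-enal
Product: 2 (E)-3-methylbuta-1,3-dien-1-yl acetate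
Conditions: isopropenyl acetate, p-toluenesulfonic acid (cat.), Cu(OAc)2 (cat.), reflux, then distillation
Reagents that add atoms: isopropenyl acetate CC(=C)OC(C)=O
Why: Acid-catalysed enol ester exchange traps the extended enol of the enal as the dienyl acetate, and only the E isomer, which can reach the s-cis form, reacts in step 2.

**Step 2**
Reactants: 2 (E)-3-methylbuta-1,3-dien-1-yl acetate, 3 2-methyl-1,4-benzoquinone
Product: 4 endo cis-decalin enedione (C1 and C8 ketones, C9=C10 and C4=C5 alkenes, H2 and H7 down, 6-OAc up)
Conditions: (R)-3,3-diphenyl-1-(2-methylphenyl)tetrahydro-1H,3H-pyrrolo[1,2-c][1,3,2]oxazaborole activated with HN(SO2CF3)2 (20 mol %), CH2Cl2, −78 °C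
Reagents that add atoms: none
Why: In this enantioselective Lewis acid catalysed quinone Diels–Alder reaction the boron cation binds the more basic C8 carbonyl (fed vinylogously by the C10 methyl), so the nucleophilic CH2 terminus C3 bonds to C2 and the acetoxy carbon C6 bonds to C7, the endo rule puts 6-OAc trans to H7 on a cis ring fusion, and the catalyst face selection fixes the absolute configuration.

**Step 3**
Reactants: 4 endo cis-decalin enedione
Product: 5 8-hydroxy enone (8-OH up, C1 ketone kept)
Conditions: NaBH4, CeCl3·7H2O, MeOH, −78 °C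
Reagents that add atoms: none
Why: Luche 1,2-reduction should take the C8 carbonyl (flanked by C9–H) before the C1 carbonyl (flanked by the C10 methyl), and hydride enters from the convex face, the side of H2 and H7, which sets C8 with its oxygen up.

**Step 4**
Reactants: 5 8-hydroxy enone
Product: 6 8-O-triethylsilyl enone
Conditions: Et3SiCl, imidazole, CH2Cl2, 0 °C
Reagents that add atoms: chlorotriethylsilane CC[Si](Cl)(CC)CC
Why: Silyl ether formation at the only free hydroxyl group masks O8 with a group that can later be removed beside a TBS ether.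

**Step 5**
Reactants: 6 8-O-triethylsilyl enone
Product: 7 1-hydroxy decalin (1-OH up)
Conditions: NaBH4, CeCl3·7H2O, MeOH, −40 °C
Reagents that add atoms: none
Why: Luche 1,2-reduction of the remaining enone from the convex face gives the allylic alcohol, whose new centre C1 is erased in the next step.

**Step 6**
Reactants: 7 1-hydroxy decalin
Product: 8 ring B diene (C2=C1–C10=C9)
Conditions: Ph2S[OC(CF3)2Ph]2, CH2Cl2, −20 °C
Reagents that add atoms: none
Why: Sulfurane-mediated dehydration is regiochemically unambiguous because the activated C1 oxygen has only one β-hydrogen, H2, which lies trans to it.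

**Step 7**
Reactants: 8 ring B diene
Product: 10 2,9-diol (2-OH down; 9-OH down; C1=C10), via endoperoxide 9 (not isolated)
Conditions: O2, 5,10,15,20-tetraphenylporphyrin (cat.), hν, CH2Cl2, −78 °C; then Zn, AcOH, 0 °C
Reagents that add atoms: oxygen O=O
Why: The [4+2] cycloaddition of singlet oxygen to the cisoid ring B diene from the convex face, anti to 8-OSiEt3 and 6-OAc, sets C9–O (and the sacrificial C2–O) down and moves the alkene to C1=C10, the electron-rich diene should outrun the ene reaction of C4=C5, and zinc then cleaves the O–O bond.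

**Step 8**
Reactants: 10 2,9-diol
Product: 11 9-O-TBS ether (tertiary 2-OH free)
Conditions: t-BuMe2SiCl, imidazole, DMF, 25 °C
Reagents that add atoms: tert-butyldimethylsilyl chloride CC(C)(C)[Si](C)(C)Cl
Why: Silylation distinguishes the secondary allylic 9-OH from the tertiary 2-OH on steric grounds and leaves the donor oxygen of the fragmentation free.

**Step 9**
Reactants: 11 9-O-TBS ether
Product: 12 2,6-diol (6-OH up, 2-OH down)
Conditions: K2CO3 (cat.), MeOH, 0 °C
Reagents that add atoms: none
Why: Base-catalysed transesterification removes the only ester and frees the allylic 6-OH without touching the silyl ethers.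

**Step 10**
Reactants: 12 2,6-diol
Product: 14 all-Z cyclodecatrienone (C2 ketone; C1=C10; C4=C5; C6=C7; 8-OSiEt3 up; 9-OTBS down), via C6 mesylate 13 (not isolated)
Conditions: MsCl, Et3N, CH2Cl2, −40 °C; then KN(SiMe3)2 (1.05 equiv), THF, −78 to 0 °C
Reagents that add atoms: methanesulfonyl chloride CS(=O)(=O)Cl (its atoms stay in 13 only)
Why: In this Grob (Wharton-type) fragmentation of a 1,3-diol monosulfonate only the secondary 6-OH is sulfonylated, the cis-decalin conformer with a pseudo-equatorial 6-mesylate holds the C2–C7 bond antiperiplanar to C6–O so that the C2 alkoxide expels mesylate, C8 (axial on ring A and cis to O6) ends up cis to C5 across the new C6=C7 bond, and the two alkenes inherited from six-membered rings stay Z.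

**Step 11**
Reactants: 14 all-Z cyclodecatrienone
Product: 15 8-hydroxy trienone
Conditions: pyridinium p-toluenesulfonate (cat.), MeOH, 0 °C
Reagents that add atoms: none
Why: Acid-catalysed methanolysis cleaves the less hindered triethylsilyl ether much faster than the TBS ether, under conditions too mild to move the β,γ-alkene into conjugation.

**Step 12**
Reactants: 15 8-hydroxy trienone, 16 2-bromoacrylic acid
Product: 17 8-O-(2-bromoacrylate)
Conditions: N,N'-dicyclohexylcarbodiimide, 4-(dimethylamino)pyridine (cat.), CH2Cl2, −20 °C
Reagents that add atoms: none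
Why: Steglich esterification acylates the free 8-OH and also drains any transannular C2 hemiketal form of 15 through the open hydroxy ketone.

**Step 13**
Reactants: 17 8-O-(2-bromoacrylate), 18 (R)-2-methylbutanoic acid
Product: 19 2-oxo-9-O-TBS germacranolide (trans lactone; C11 down and H7 up; 6-O-acyl up)
Conditions: 18 (3 equiv) premixed with Cs2CO3 (3 equiv), Pd2(dba)3·CHCl3 (5 mol %), Fe(C5H4PPh2)2 (12 mol %), DMSO, 25–40 °C
Reagents that add atoms: none
Why: Zerovalent palladium inserts into the activated C11–Br bond of 17, the vinylpalladium bromide adds syn across C6=C7 with C11 bonding to C7, the C6–Pd bond collapses onto the neighbouring C4=C5 bond to give a C4–C5–C6 π-allyl complex of divalent palladium, and free cesium (R)-2-methylbutanoate attacks this complex at C6 from the face opposite the metal, which returns zerovalent palladium. The closest known reaction type is the intramolecular Heck cyclisation onto a 1,3-diene followed by carboxylate capture of the π-allyl intermediate (Heck/anion-capture cascade), and the same 5-exo insertion of an ester-tethered α-vinylpalladium unit is the ring-forming event in the palladium-catalysed cyclisation of allylic 2-alkynoates to α-alkylidene-γ-butyrolactones. The only ring closed is the γ-lactone (C11, C12, O, C8, C7), by 5-exo-trig carbopalladation, whereas 6-endo attack at C6 would forfeit the π-allyl stabilisation. C7 is controlled by C8, because allylic 1,3-strain with the cis C5 substituent of the Z alkene holds H8 in the alkene plane, so the tether reaches only the face on which O8 lies and H7 ends up trans to H8; C6 is controlled by the mechanism, since syn carbopalladation plus external carboxylate attack is a net anti addition to a Z alkene and places O6 opposite to C11, as in the target. The step needs oxidative addition to outrun ionisation of the dienylic C8–O ester, which the electron-poor C–Br bond secures, and it needs capture at C6 rather than C4, which is secured because C4 is a fully substituted terminus whose tertiary ester would re-ionise. The chelating diphosphine keeps the carboxylate off the metal so that attack stays external, and the C4=C5 geometry is kept because the π-allyl unit does not rotate at its tertiary terminus.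

**Step 14**
Reactants: 19 2-oxo-9-O-TBS germacranolide
Product: 20 9-O-TBS ether of the target (2-OH up, 2S)
Conditions: (R)-1-methyl-3,3-diphenyltetrahydro-1H,3H-pyrrolo[1,2-c][1,3,2]oxazaborole (20 mol %), catecholborane, toluene, −78 °C
Reagents that add atoms: none
Why: In the Corey–Bakshi–Shibata reduction the catalyst, with the alkenyl branch C1 as the large group, delivers hydride 1,2 to the face that gives the 2S allylic alcohol, while the lactone, the ester and the α-methylene unit are not attacked by catecholborane at this temperature.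

**Step 15**
Reactants: 20 9-O-TBS ether of the target
Product: 21 target CNP0176600.1
Conditions: HF·pyridine, pyridine, THF, 0 °C
Reagents that add atoms: none
Why: Buffered fluoride desilylation frees 9-OH only after C2 has ceased to be a ketone, which avoids closure of a Z-γ-hydroxy enone to a furan and leaves the esters and the α-methylene lactone intact.

**Compound list**

1 | 3-methylbut-2-enal | CC(C)=CC=O | starting material
2 | (E)-3-methylbuta-1,3-dien-1-yl acetate | CC(=O)O/C=C/C(C)=C | intermediate
3 | 2-methyl-1,4-benzoquinone | CC1=CC(=O)C=CC1=O | starting material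
4 | (4aS,5R,8aS)-5-acetoxy-2,7-dimethyl-4a,5,8,8a-tetrahydronaphthalene-1,4-dione; cis-decalin with C1 and C8 ketones, H2 and H7 down, 6-OAc up | O=C1C=C(C)C(=O)[C@H]2CC(C)=C[C@@H](OC(C)=O)[C@@H]12 | intermediate
5 | 8-hydroxy enone: 4 with C8 reduced, 8-OH up | O[C@H]1C=C(C)C(=O)[C@H]2CC(C)=C[C@@H](OC(C)=O)[C@@H]12 | intermediate
6 | 8-O-triethylsilyl ether of 5 | CC[Si](CC)(CC)O[C@H]1C=C(C)C(=O)[C@H]2CC(C)=C[C@@H](OC(C)=O)[C@@H]12 | intermediate
7 | 1-hydroxy decalin: 6 with C1 reduced, 1-OH up | CC[Si](CC)(CC)O[C@H]1C=C(C)[C@@H](O)[C@H]2CC(C)=C[C@@H](OC(C)=O)[C@@H]12 | intermediate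
8 | ring B diene C2=C1–C10=C9; H7 down, 6-OAc and 8-OSiEt3 up | CC[Si](CC)(CC)O[C@H]1C=C(C)C=C2CC(C)=C[C@@H](OC(C)=O)[C@@H]12 | intermediate
9 | 2,9-endoperoxide of 8, peroxide bridge down, C1=C10 | CC[Si](CC)(CC)O[C@H]1[C@@H]3OO[C@]2(C=C3C)CC(C)=C[C@@H](OC(C)=O)[C@@H]12 | intermediate
10 | 2,9-diol: tertiary 2-OH and secondary 9-OH both down, cis ring fusion | CC[Si](CC)(CC)O[C@H]1[C@H](O)C(C)=C[C@@]2(O)CC(C)=C[C@@H](OC(C)=O)[C@@H]12 | intermediate
11 | 9-O-TBS ether of 10 | CC[Si](CC)(CC)O[C@H]1[C@H](O[Si](C)(C)C(C)(C)C)C(C)=C[C@@]2(O)CC(C)=C[C@@H](OC(C)=O)[C@@H]12 | intermediate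
12 | 2,6-diol: 11 without the acetyl group, 6-OH up | CC[Si](CC)(CC)O[C@H]1[C@H](O[Si](C)(C)C(C)(C)C)C(C)=C[C@@]2(O)CC(C)=C[C@@H](O)[C@@H]12 | intermediate
13 | C6 mesylate of 12 | CC[Si](CC)(CC)O[C@H]1[C@H](O[Si](C)(C)C(C)(C)C)C(C)=C[C@@]2(O)CC(C)=C[C@@H](OS(C)(=O)=O)[C@@H]12 | intermediate
14 | (1(10)Z,4Z,6Z)-4,10-dimethylcyclodeca-1(10),4,6-trien-2-one with 8-OSiEt3 up and 9-OTBS down | CC[Si](CC)(CC)O[C@@H]1/C=C\C=C(\C)CC(=O)/C=C(/C)[C@H]1O[Si](C)(C)C(C)(C)C | intermediate
15 | 8-hydroxy trienone: 14 without the triethylsilyl group | O[C@@H]1/C=C\C=C(\C)CC(=O)/C=C(/C)[C@H]1O[Si](C)(C)C(C)(C)C | intermediate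
16 | 2-bromoacrylic acid | C=C(Br)C(=O)O | starting material
17 | 8-O-(2-bromoacrylate) of 15 | C=C(Br)C(=O)O[C@@H]1/C=C\C=C(\C)CC(=O)/C=C(/C)[C@H]1O[Si](C)(C)C(C)(C)C | intermediate
18 | (R)-2-methylbutanoic acid | CC[C@@H](C)C(=O)O | starting material
19 | 2-oxo-9-O-TBS germacranolide: target skeleton with a C2 ketone and 9-OTBS | C=C1C(=O)O[C@@H]2[C@@H]1[C@H](OC(=O)[C@H](C)CC)/C=C(/C)CC(=O)/C=C(/C)[C@H]2O[Si](C)(C)C(C)(C)C | intermediate
20 | 9-O-TBS ether of the target (2S alcohol) | C=C1C(=O)O[C@@H]2[C@@H]1[C@H](OC(=O)[C@H](C)CC)/C=C(/C)C[C@H](O)/C=C(/C)[C@H]2O[Si](C)(C)C(C)(C)C | intermediate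
21 | (1(10)Z,4Z,2S,6R,7S,8R,9R)-2,9-dihydroxy-6-[(2R)-2-methylbutanoyloxy]germacra-1(10),4,11(13)-trien-12,8-olide | C=C1C(=O)O[C@@H]2[C@@H]1[C@H](OC(=O)[C@H](C)CC)/C=C(/C)C[C@H](O)/C=C(/C)[C@H]2O | target

Total step count: 15. Longest linear sequence: 15 steps (1 to 21).

**Steps most likely to fail**

First, step 13.
- Zerovalent palladium may ionise the dienylic C8–O ester before it inserts into the C–Br bond.
- The π-allyl intermediate may lose a proton and give a triene.
- Metal-bound delivery of the carboxylate may erode the C6 configuration.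

The fallback sets out from 15 and replaces palladium by a carbenoid and a temporary bond. Steglich esterification with diethylphosphonoacetic acid gives the phosphonoacetate F1. Diazo transfer with 4-acetamidobenzenesulfonyl azide and K2CO3 in MeCN gives the diazo ester F2. Rh2(OAc)4-catalysed intramolecular cyclopropanation of C6=C7 then closes the same C7–C11 bond together with a sacrificial C6–C11 bond, under the same allylic-strain control, and gives the vinylcyclopropane lactone F3. Cesium (R)-2-methylbutanoate opens the doubly activated cyclopropane at the allylic carbon C6 with inversion. The released phosphonate carbanion is intercepted by formaldehyde in a Horner–Wadsworth–Emmons methylenation, and the route is rejoined at 19.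

Second, step 10.
- The allylic mesylate may ionise or undergo allylic substitution before the alkoxide is formed.
- Fragmentation through the wrong conformer would erode the C6=C7 geometry.
- Enolisation of the product may move the C4=C5 alkene into conjugation.

The fallback sets out from 12 and moves the fragmentation one oxidation level higher. MnO2 oxidises the allylic 6-OH to the β-hydroxy enone F4. KN(SiMe3)2 at low temperature triggers retro-aldol opening of the C2–C7 bond, and the ring-opened C7 enolate is trapped on oxygen with N-phenylbis(trifluoromethanesulfonimide) as the dienyl triflate F5. Reduction with Pd(OAc)2, PPh3, HCO2H and Et3N replaces the triflate by hydrogen with retention, and the route is rejoined at 14.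

Third, step 3.
- Discrimination between the C8 and C1 carbonyl groups may be poor.
- Over-reduction may occur.
- Acetic acid may be lost from the β-acetoxy ketone.

The fallback sets out from 2 and changes the dienophile, so that only one carbonyl group exists. Oxidation of commercial 4-methoxy-3-methylphenol with PhI(OAc)2 in MeOH gives the quinone monoketal F6. Its Diels–Alder reaction with 2, catalysed by TiCl2(OiPr)2 and (R)-1,1'-bi-2-naphthol, is directed by the single C8 carbonyl and gives the ketal adduct F7. Luche reduction gives the alcohol F8, and Et3SiCl with imidazole gives the silyl ether F9. Mild hydrolysis of the allylic ketal (oxalic acid on wet silica, CH2Cl2) rejoins the route at 6.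

**Further compounds**

F1 | step 13 | 8-O-(diethylphosphonoacetate) of 15 | CCOP(=O)(OCC)CC(=O)O[C@@H]1/C=C\C=C(\C)CC(=O)/C=C(/C)[C@H]1O[Si](C)(C)C(C)(C)C
F2 | step 13 | 8-O-(diazo(diethylphosphono)acetate) of 15 | CCOP(=O)(OCC)C(=[N+]=[N-])C(=O)O[C@@H]1/C=C\C=C(\C)CC(=O)/C=C(/C)[C@H]1O[Si](C)(C)C(C)(C)C
F3 | step 13 | vinylcyclopropane lactone with C7–C11 and temporary C6–C11 bonds, C11 down, phosphonate on C11 | CCOP(=O)(OCC)[C@@]13C(=O)O[C@@H]2[C@@H]1[C@@H]3/C=C(/C)CC(=O)/C=C(/C)[C@H]2O[Si](C)(C)C(C)(C)C
F4 | step 10 | β-hydroxy enone: 12 with a C6 ketone | CC[Si](CC)(CC)O[C@H]1[C@H](O[Si](C)(C)C(C)(C)C)C(C)=C[C@@]2(O)CC(C)=CC(=O)[C@@H]12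
F5 | step 10 | ring-opened dienyl triflate: 14 with OSO2CF3 on C6 | CC[Si](CC)(CC)O[C@@H]1/C=C(OS(=O)(=O)C(F)(F)F)\C=C(\C)CC(=O)/C=C(/C)[C@H]1O[Si](C)(C)C(C)(C)C
F6 | step 3 | 4,4-dimethoxy-3-methylcyclohexa-2,5-dienone | COC1(OC)C=CC(=O)C=C1C
F7 | step 3 | endo adduct with C1 as dimethyl ketal and a C8 ketone | O=C1C=C(C)C(OC)(OC)[C@H]2CC(C)=C[C@@H](OC(C)=O)[C@@H]12
F8 | step 3 | 8-hydroxy ketal, 8-OH up | O[C@H]1C=C(C)C(OC)(OC)[C@H]2CC(C)=C[C@@H](OC(C)=O)[C@@H]12
F9 | step 3 | 8-O-triethylsilyl ketal | CC[Si](CC)(CC)O[C@H]1C=C(C)C(OC)(OC)[C@H]2CC(C)=C[C@@H](OC(C)=O)[C@@H]12
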